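(The numbers in the tables were computed for substances that don't exist.)

An invariant stands in the winter run: first product minus substrate, in percent of the substrate charged, is 20 percentage points at 3.00 h and 21 points at 12.0 h, while substrate falls from 11.1% to 0.5%. So I read one step that removes a substrate and a first product together. The mean over the four winter readings, 20 points, I call the surplus. While that pairing step runs by itself, first product equals surplus plus remaining substrate, so a positive surplus is where first product ends, and a negative one leaves substrate instead. Each substrate turned into first product raises the surplus by two.

| flask | substrate | partner | temperature | remark | time |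
|---|---|---|---|---|---|
| winter | 0.050 M | 0.060 M | 60 °C | run made earlier |  |
| noon | 0.050 M | 0.090 M | 60 °C | run made earlier |  |
| maple | 0.050 M (in portions, 4, over 15 h) | 0.0600 M | 60 °C | first portion at the start, last at 15 h | 20 h |
| cedar | 0.050 M | 0.0600 M (fed, over 15 h) |  | the addition at 40 °C, then warmed to 60 °C; the feed brings no volume worth counting | 20 h |
| elm | 0.050 M (fed, over 15 h) | 0.0600 M | 60 °C | all else is in the flask from the start; the feed brings no volume worth counting | 20 h |
| oak | 0.050 M | 0.0600 M |  | everything together at the start at 40 °C, warmed to 60 °C at 15 h | 20 h |
| ash | 0.050 M | 0.0600 M | 60 °C | everything together at the start | 20 h |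

| run | time / h | first product / % | substrate / % |
|---|---|---|---|
| winter | 3.00 | 31.1 | 11.1 |
| winter | 6.00 | 24.6 | 4.3 |
| winter | 10.0 | 22.0 | 2.2 |
| winter | 12.0 | 21.5 | 0.5 |
| noon | 0.833 | 41.1 | 14.0 |
| noon | 2.00 | 36.3 | 6.6 |
| noon | 4.00 | 33.1 | 3.2 |
| noon | 6.00 | 31.1 | 0.6 |

(readings scatter by 0.5 percentage points)

- the earlier runs do not show what temperature does; that part of a forecast is a guess
- a reading or a percentage of first product counts all its forms, free or not

1. the flask with the highest amount of first product, in percent of the substrate charged ("all alike" if they lie within 1.5 percentage points) (maple / cedar / elm / oak / ash / all alike)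
2. final first product, as a percentage of the substrate charged, in maple
3. final first product, as a percentage of the substrate charged, in cedar
4. final first product, as a percentage of the substrate charged, in elm
5. final first product, as a percentage of the substrate charged, in oak
6. final first product, as a percentage of the substrate charged, in ash

Two views part here. A colleague notes that the noon run had more partner, by 60.0% of the substrate charged, yet its last surplus of 30 points means just 5.1 points more substrate turned over. He concludes that partner destroys itself, and that feeding it thin saves it.

I reckon with the surplus instead. Between the first two winter readings, the pairing gives first product a mean life of 0.946 h among substrate as charged (pseudo-first-order, a reading with its scatter). That is far shorter than the feed of 15 h. In cedar, then, first product is eaten about as fast as it forms, so each partner costs two substrates; the share turned over tends to 0.5 of the charge and the surplus tends to zero, if cooling slows both steps alike, which is a guess.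

In elm, the winter surplus already stood at 3.00 h, when 20.0% of the substrate would be in, so I expect a surplus near −60 points and no first product; maple goes likewise. Ash repeats winter, so it should end near 20 points. Oak has the same charges but starts at 40 °C, and first product there is surplus plus whatever substrate remains after its short warm stretch. I rank oak, then ash, then cedar, with maple and elm last.

The forecast reads maple 5%, cedar 31%, elm 5%, oak 23%, ash 21%, with cedar highest: “Cedar keeps partner low, which cuts self-loss”.

The flasks give maple 0.0510%, cedar 10.2%, elm 0.0262%, oak 26.9%, ash 20.3%, with oak highest.

    substrate + partner → first product (k = 0.770 M⁻¹ min⁻¹, Ea = 63.0 kJ mol⁻¹)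
    partner + first product → bis adduct (k = 0.640 M⁻¹ min⁻¹, Ea = 59.0 kJ mol⁻¹)
    partner + bis adduct → triple product (k = 1.90 M⁻¹ min⁻¹, Ea = 78.0 kJ mol⁻¹)
    partner + triple product → tetra adduct (k = 1.20 M⁻¹ min⁻¹, Ea = 72.0 kJ mol⁻¹)
    2 substrate → homo dimer (k = 4.10 × 10⁻⁵ M⁻¹ min⁻¹, Ea = 106 kJ mol⁻¹)
    crystals ⇌ first product, rate k6*(cs6 - [first product]) while solid is left; crystals form when [first product] > cs6 (solubility = 8.10 mM, k = 0.130 min⁻¹)
    substrate + first product → side product (k = 0.480 M⁻¹ min⁻¹, Ea = 68.0 kJ mol⁻¹)
    (constants at 60 °C)

Oak's surplus at 20.0 h is 24 points, which is 3.6 points above the winter 20 points, and its first product stands at 23.9% after 200 h. The scheme holds no step of partner with itself. Among the slow additions, cedar keeps more first product than maple or elm, with a surplus of 6.8 points. Elm's surplus is −46 points. A repeat of elm at 35 °C holds 13.7% first product and 31.0% substrate at 20.0 h, with 2.49% of its partner charge left, a surplus of −17 points.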